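**Plan**
Locants: tetralin numbering is used throughout, also for open-chain intermediates (C1 diarylmethine; C2 and C3 carry the CH2OMe carbons C9 and C9'; C4 benzylic CH2; C4a/C8a fusion carbons). Ring A is the fused dimethoxyarene, ring B the carbocycle, ring C the pendant 3,4-dimethoxyphenyl group.
Retrosynthesis: the two hydrogens on C2 and C3 are removed first, then the C2=C3 bond is cut by ring-closing metathesis. This works because C2 and C3 are neighbours in ring B and each carries exactly one CH2OMe carbon, so ring B can exist as a tetrasubstituted cyclohexene whose only stereocentre is C1.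
Further cuts: C4–C4a (Stille coupling), the C2 methylidene and the C9 oxidation level (Mannich/elimination, reduction, methylation), C1–ring C (conjugate arylation), C1=C2 (olefination of 2-bromo-4,5-dimethoxybenzaldehyde).
Forward: the C1–C2–C9 chain is grown on ring A, ring C is added at C1, the C4–C3–C9' arm is coupled to C4a, C2 is methylenated, and ring B (the only ring made) is closed in step 10 and saturated in step 11.
Stereochemistry: C1 (S) comes from the Rh/(R)-BINAP aryl transfer; C2 (S) and C3 (R) come from syn addition of H2 to C2=C3 on the face away from the pseudoaxial ring C, which puts ring C, C9 and C9' all cis.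

Key step: step 10

Assumption: in step 2 the (R)-BINAP/rhodium catalyst is taken to deliver the aryl group to the re face of the α-carbon of the (E)-enoate, as the accepted model for this catalyst family predicts; should the sense be found opposite, (S)-BINAP is used and nothing else changes.

Step 1
Reactants: 1 2-bromo-4,5-dimethoxybenzaldehyde; 2 triethyl phosphonoacetate
Product: 3 ethyl (2E)-3-(2-bromo-4,5-dimethoxyphenyl)prop-2-enoate
Conditions: NaH, THF, 0 °C → rt
Reagents that add atoms: none
Why: Horner–Wadsworth–Emmons olefination of an aromatic aldehyde with a stabilised phosphonate anion should give the (E)-cinnamate, and the aryl bromide is inert to NaH in THF.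

Step 2
Reactants: 3 ethyl (2E)-3-(2-bromo-4,5-dimethoxyphenyl)prop-2-enoate; 4 3,4-dimethoxyphenylboronic acid
Product: 5 ethyl (3S)-3-(2-bromo-4,5-dimethoxyphenyl)-3-(3,4-dimethoxyphenyl)propanoate
Conditions: 4 (3 equiv), Rh(acac)(C2H4)2 (3 mol%), (R)-BINAP (3.3 mol%), 1,4-dioxane/H2O (10:1), 100 °C
Reagents that add atoms: none
Why: Rhodium-catalysed asymmetric 1,4-addition of an arylboronic acid to an enoate (Hayashi–Miyaura reaction): the aryl–rhodium species formed by transmetalation inserts the cinnamate, the (R)-BINAP ligand directs ring C to the re face of the α-carbon and so sets C1 as S, and water protonates the rhodium enolate while the aryl bromide stays untouched.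

Step 3
Reactants: 6 3-chloro-2-(chloromethyl)prop-1-ene
Product: 7 3-chloro-2-(methoxymethyl)prop-1-ene
Conditions: NaOMe (1 equiv), MeOH, 0 → 40 °C, threefold excess of 6, fractional distillation
Reagents that add atoms: sodium methoxide, C[O-].[Na+]
Why: Williamson ether synthesis by SN2 displacement of one allylic chloride, the excess of dichloride limiting the second substitution.

Step 4
Reactants: 7 3-chloro-2-(methoxymethyl)prop-1-ene
Product: 9 tributyl[2-(methoxymethyl)prop-2-en-1-yl]stannane, via [2-(methoxymethyl)prop-2-en-1-yl]magnesium chloride 8 (not isolated)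
Conditions: Mg turnings, Bu3SnCl, THF, ultrasound, 20–30 °C
Reagents that add atoms: tributyltin chloride, CCCC[Sn](Cl)(CCCC)CCCC
Why: Barbier-type stannylation in which the allylmagnesium chloride is trapped by Bu3SnCl as it forms, which suppresses Wurtz coupling, and the allyl unit is symmetrical toward 1,3-transposition so only one stannane can result.

Step 5
Reactants: 5 ethyl (3S)-3-(2-bromo-4,5-dimethoxyphenyl)-3-(3,4-dimethoxyphenyl)propanoate; 9 tributyl[2-(methoxymethyl)prop-2-en-1-yl]stannane
Product: 10 ethyl (3S)-3-{4,5-dimethoxy-2-[2-(methoxymethyl)prop-2-en-1-yl]phenyl}-3-(3,4-dimethoxyphenyl)propanoate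
Conditions: Pd2(dba)3 (2.5 mol%), [HP(t-Bu)3]BF4 (10 mol%), CsF (2.2 equiv), 1,4-dioxane, 90 °C
Reagents that add atoms: none
Why: Stille cross-coupling in which the bulky, electron-rich zerovalent palladium–P(t-Bu)3 catalyst inserts into the hindered, electron-rich aryl bromide, fluoride assists allyl transfer from tin and reductive elimination forms the C4a–C4 bond, while the ester and C1 are inert and the substrate contains no alkene that could compete by Heck cyclisation.

Step 6
Reactants: 10 ethyl (3S)-3-{4,5-dimethoxy-2-[2-(methoxymethyl)prop-2-en-1-yl]phenyl}-3-(3,4-dimethoxyphenyl)propanoate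
Product: 11 ethyl (3S)-2-[(dimethylamino)methyl]-3-{4,5-dimethoxy-2-[2-(methoxymethyl)prop-2-en-1-yl]phenyl}-3-(3,4-dimethoxyphenyl)propanoate (both epimers at the ester α-carbon)
Conditions: LiN(i-Pr)2 (1.15 equiv), THF, −78 °C; then CH2=NMe2+ I−, −78 °C → rt
Reagents that add atoms: N,N-dimethylmethylideneammonium iodide, C=[N+](C)C.[I-]
Why: Mannich aminomethylation of the lithium ester enolate by the preformed iminium salt, where the new centre at C2 is formed without control and is erased in step 7, and the far less acidic C1–H and benzylic C4–H are not deprotonated at −78 °C.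

Step 7
Reactants: 11 ethyl (3S)-2-[(dimethylamino)methyl]-3-{4,5-dimethoxy-2-[2-(methoxymethyl)prop-2-en-1-yl]phenyl}-3-(3,4-dimethoxyphenyl)propanoate
Product: 13 ethyl 2-[(S)-{4,5-dimethoxy-2-[2-(methoxymethyl)prop-2-en-1-yl]phenyl}(3,4-dimethoxyphenyl)methyl]prop-2-enoate, via trimethylammonium iodide 12 (not isolated)
Conditions: MeI, MeOH, rt; evaporate; then K2CO3, CH2Cl2/H2O, rt
Reagents that add atoms: none
Why: Exhaustive N-methylation turns the amine into a leaving group and carbonate then triggers E1cB (Hofmann-type) elimination to the α-methylene ester, a base too weak to remove the diarylmethine C1–H, so C1 keeps its configuration while the C2 centre disappears.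

Step 8
Reactants: 13 ethyl 2-[(S)-{4,5-dimethoxy-2-[2-(methoxymethyl)prop-2-en-1-yl]phenyl}(3,4-dimethoxyphenyl)methyl]prop-2-enoate
Product: 14 2-[(S)-{4,5-dimethoxy-2-[2-(methoxymethyl)prop-2-en-1-yl]phenyl}(3,4-dimethoxyphenyl)methyl]prop-2-en-1-ol
Conditions: i-Bu2AlH (2.5 equiv), CH2Cl2, −78 → 0 °C; aq potassium sodium tartrate
Reagents that add atoms: none
Why: 1,2-Reduction of the conjugated ester by diisobutylaluminium hydride at low temperature should give the primary allylic alcohol without touching either 1,1-disubstituted alkene.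

Step 9
Reactants: 14 2-[(S)-{4,5-dimethoxy-2-[2-(methoxymethyl)prop-2-en-1-yl]phenyl}(3,4-dimethoxyphenyl)methyl]prop-2-en-1-ol
Product: 15 1-[(1S)-1-(3,4-dimethoxyphenyl)-2-(methoxymethyl)prop-2-en-1-yl]-4,5-dimethoxy-2-[2-(methoxymethyl)prop-2-en-1-yl]benzene
Conditions: NaH (1.1 equiv), MeI, THF, 0 °C → rt
Reagents that add atoms: iodomethane, CI
Why: Williamson etherification in which the sodium alkoxide of the primary allylic alcohol is methylated at 0 °C, faster than the heterogeneous hydride could deprotonate the diarylmethine C1–H.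

Step 10
Reactants: 15 1-[(1S)-1-(3,4-dimethoxyphenyl)-2-(methoxymethyl)prop-2-en-1-yl]-4,5-dimethoxy-2-[2-(methoxymethyl)prop-2-en-1-yl]benzene
Product: 16 (1S)-1-(3,4-dimethoxyphenyl)-6,7-dimethoxy-2,3-bis(methoxymethyl)-1,4-dihydronaphthalene
Conditions: RuCl2[1,3-bis(2-methylphenyl)imidazolidin-2-ylidene](=CH-C6H4-2-O-i-Pr) (second-generation Hoveyda–Grubbs catalyst with the N-o-tolyl carbene, 2 × 5 mol%), 1,4-benzoquinone (10 mol%), degassed toluene (5 mM), 80 °C, argon sparge
Reagents that add atoms: none
Why: The ruthenium carbene first exchanges onto the unhindered methylidene of the arm on C4a to give a C3-centred disubstituted alkylidene, which undergoes [2+2] cycloaddition with the C2 methylidene next to C1; cycloreversion of the ruthenacyclobutane releases the C2=C3 alkene and Ru=CH2, and the ethene formed on the next turnover is swept out by the argon stream. The closest known reaction type is ring-closing metathesis of two 1,1-disubstituted alkenes to tetrasubstituted cyclohexenes with ruthenium N-heterocyclic carbene catalysts, for which the less hindered N-o-tolyl carbene and hot dilute toluene are the usual choice. Ring B closes as a six-membered carbocycle in which both metathesis carbons, C2 and C3, become ring members (endocyclic alkene) while the two methylidene carbons leave as ethene. No stereocentre is created, and C1 is carried through unchanged because the medium is neutral and aprotic. The step needs ring closure to win over oligomerisation and the double bonds to stay where they are: the ortho placement of the two arms on C4a and C8a of ring A keeps the alkenes within reach of each other, 1,1-disubstituted alkenes are slow to couple intermolecularly, high dilution is used, and benzoquinone removes ruthenium hydrides that could move the new alkene toward C1.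

Step 11
Reactants: 16 (1S)-1-(3,4-dimethoxyphenyl)-6,7-dimethoxy-2,3-bis(methoxymethyl)-1,4-dihydronaphthalene
Product: 17 (1S,2S,3R)-1-(3,4-dimethoxyphenyl)-6,7-dimethoxy-2,3-bis(methoxymethyl)-1,2,3,4-tetrahydronaphthalene
Conditions: [Ir(cod)(PCy3)(py)]PF6 (5 mol%), H2 (1–50 bar), CH2Cl2, 0 °C → rt
Reagents that add atoms: none
Why: Homogeneous hydrogenation with a cationic iridium catalyst of the kind that reduces tetrasubstituted alkenes: ring C on C1 is held pseudoaxial by the peri hydrogen on C8 and by C9 on C2 and covers one face of C2=C3, so both hydrogens arrive syn on the opposite face, which sets C2 as S and C3 as R with ring C, C9 and C9' all cis.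

**Compound list**
1 | 2-bromo-4,5-dimethoxybenzaldehyde | COc1cc(Br)c(C=O)cc1OC | starting material
2 | triethyl phosphonoacetate | CCOC(=O)CP(=O)(OCC)OCC | starting material
3 | ethyl (2E)-3-(2-bromo-4,5-dimethoxyphenyl)prop-2-enoate | CCOC(=O)/C=C/c1cc(OC)c(OC)cc1Br | intermediate
4 | 3,4-dimethoxyphenylboronic acid | COc1ccc(B(O)O)cc1OC | starting material
5 | ethyl (3S)-3-(2-bromo-4,5-dimethoxyphenyl)-3-(3,4-dimethoxyphenyl)propanoate | Brc1cc(OC)c(OC)cc1[C@H](c1ccc(OC)c(OC)c1)CC(=O)OCC | intermediate
6 | 3-chloro-2-(chloromethyl)prop-1-ene | C=C(CCl)CCl | starting material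
7 | 3-chloro-2-(methoxymethyl)prop-1-ene | C=C(CCl)COC | intermediate
8 | [2-(methoxymethyl)prop-2-en-1-yl]magnesium chloride | C=C(COC)C[Mg]Cl | intermediate
9 | tributyl[2-(methoxymethyl)prop-2-en-1-yl]stannane | C=C(COC)C[Sn](CCCC)(CCCC)CCCC | intermediate
10 | ethyl (3S)-3-{4,5-dimethoxy-2-[2-(methoxymethyl)prop-2-en-1-yl]phenyl}-3-(3,4-dimethoxyphenyl)propanoate | C=C(COC)Cc1cc(OC)c(OC)cc1[C@H](c1ccc(OC)c(OC)c1)CC(=O)OCC | intermediate
11 | ethyl (3S)-2-[(dimethylamino)methyl]-3-{4,5-dimethoxy-2-[2-(methoxymethyl)prop-2-en-1-yl]phenyl}-3-(3,4-dimethoxyphenyl)propanoate (both epimers at the ester α-carbon) | C=C(COC)Cc1cc(OC)c(OC)cc1[C@H](c1ccc(OC)c(OC)c1)C(CN(C)C)C(=O)OCC | intermediate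
12 | [(3S)-2-(ethoxycarbonyl)-3-{4,5-dimethoxy-2-[2-(methoxymethyl)prop-2-en-1-yl]phenyl}-3-(3,4-dimethoxyphenyl)propyl]trimethylammonium iodide (both epimers at the ester α-carbon) | C=C(COC)Cc1cc(OC)c(OC)cc1[C@H](c1ccc(OC)c(OC)c1)C(C[N+](C)(C)C)C(=O)OCC.[I-] | intermediate
13 | ethyl 2-[(S)-{4,5-dimethoxy-2-[2-(methoxymethyl)prop-2-en-1-yl]phenyl}(3,4-dimethoxyphenyl)methyl]prop-2-enoate | C=C(COC)Cc1cc(OC)c(OC)cc1[C@H](c1ccc(OC)c(OC)c1)C(=C)C(=O)OCC | intermediate
14 | 2-[(S)-{4,5-dimethoxy-2-[2-(methoxymethyl)prop-2-en-1-yl]phenyl}(3,4-dimethoxyphenyl)methyl]prop-2-en-1-ol | C=C(COC)Cc1cc(OC)c(OC)cc1[C@H](c1ccc(OC)c(OC)c1)C(=C)CO | intermediate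
15 | 1-[(1S)-1-(3,4-dimethoxyphenyl)-2-(methoxymethyl)prop-2-en-1-yl]-4,5-dimethoxy-2-[2-(methoxymethyl)prop-2-en-1-yl]benzene | C=C(COC)Cc1cc(OC)c(OC)cc1[C@H](c1ccc(OC)c(OC)c1)C(=C)COC | intermediate
16 | (1S)-1-(3,4-dimethoxyphenyl)-6,7-dimethoxy-2,3-bis(methoxymethyl)-1,4-dihydronaphthalene | COCC1=C(COC)[C@@H](c2ccc(OC)c(OC)c2)c2cc(OC)c(OC)cc2C1 | intermediate
17 | (1S,2S,3R)-1-(3,4-dimethoxyphenyl)-6,7-dimethoxy-2,3-bis(methoxymethyl)-1,2,3,4-tetrahydronaphthalene | COC[C@@H]1Cc2cc(OC)c(OC)cc2[C@H](c2ccc(OC)c(OC)c2)[C@@H]1COC | target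

**Count**
Total steps: 11. Longest linear sequence: 9 steps (1, 2, 5, 6, 7, 8, 9, 10, 11; the stannane branch, steps 3 and 4, joins at step 5 and is equally long).

**Steps most likely to fail**

Step 10. The closure may stall after the catalyst has loaded onto the C4a arm, because cycloaddition onto the methylidene flanked by the diarylmethine C1 is slow. The decomposing catalyst then forms ruthenium hydrides that shift the allyl ether double bonds or move C2=C3 toward C1, which would erase the C1 configuration. The fallback sets out from 14 and comes back at 16. The free allylic alcohol 14 is treated with the same ruthenium carbene (toluene, 80 °C). A hydroxyl group next to an alkene is a known accelerating group in ruthenium metathesis, so the catalyst should engage the hindered C2 methylidene first, and the ring-closing event becomes attack of a C2-centred alkylidene on the unhindered C3 methylidene. This should give [(1S)-1-(3,4-dimethoxyphenyl)-6,7-dimethoxy-3-(methoxymethyl)-1,4-dihydronaphthalen-2-yl]methanol F1. Neutral O-methylation of F1 (MeI, Ag2O, MeCN, rt) then gives 16.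

Step 11. Hydrogen delivery may discriminate poorly between the two faces, the tetrasubstituted alkene may resist reduction, or an iridium hydride may shift the double bond into conjugation with the arenes through C1 before reduction. The fallback sets out from 13 and comes back at 17; it moves the ring closure and the reduction to the ester oxidation level. Ring-closing metathesis of acrylate 13 with the ruthenium carbene of step 10 should give ethyl (1S)-1-(3,4-dimethoxyphenyl)-6,7-dimethoxy-3-(methoxymethyl)-1,4-dihydronaphthalene-2-carboxylate F2. Its double bond is held in place by conjugation with the ester, and conjugated C2=C3 esters and lactones of 1-aryl-1,4-dihydronaphthalenes are a class in which heterogeneous hydrogenation anti to the C1 aryl group is well established. Hydrogenation over Rh/Al2O3 (H2, 50 bar, EtOAc) should therefore give ethyl (1S,2S,3R)-1-(3,4-dimethoxyphenyl)-6,7-dimethoxy-3-(methoxymethyl)-1,2,3,4-tetrahydronaphthalene-2-carboxylate F3. Reduction with LiAlH4 (THF, 0 °C) gives [(1S,2S,3R)-1-(3,4-dimethoxyphenyl)-6,7-dimethoxy-3-(methoxymethyl)-1,2,3,4-tetrahydronaphthalen-2-yl]methanol F4, and methylation (NaH, MeI, THF) gives 17.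

Step 2. Insertion of the electron-rich, ortho-substituted cinnamate into the aryl–rhodium bond may be slower than protodeboronation of the boronic acid, or the enantioselection may be insufficient. The fallback sets out from 3 and comes back at 5; it replaces catalyst control by auxiliary control. Saponification of 3 (LiOH, THF/H2O) gives (2E)-3-(2-bromo-4,5-dimethoxyphenyl)prop-2-enoic acid F5. Pivaloyl chloride and Et3N convert it into (2E)-3-(2-bromo-4,5-dimethoxyphenyl)prop-2-enoic 2,2-dimethylpropanoic anhydride F6, which acylates lithiated (4R)-4-phenyl-1,3-oxazolidin-2-one to give (4R)-3-[(2E)-3-(2-bromo-4,5-dimethoxyphenyl)prop-2-enoyl]-4-phenyl-1,3-oxazolidin-2-one F7. The cuprate from 3,4-dimethoxyphenylmagnesium bromide and CuBr·SMe2 (THF, −40 → −20 °C) should add to the magnesium-chelated s-cis imide on the face opposite the 4-phenyl group. This gives (4R)-3-[(3S)-3-(2-bromo-4,5-dimethoxyphenyl)-3-(3,4-dimethoxyphenyl)propanoyl]-4-phenyl-1,3-oxazolidin-2-one F8. Ethanolysis (EtOMgBr, EtOH/THF, 0 °C) removes the auxiliary and gives ester 5.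

**Further compounds**
F1 | step 10 | [(1S)-1-(3,4-dimethoxyphenyl)-6,7-dimethoxy-3-(methoxymethyl)-1,4-dihydronaphthalen-2-yl]methanol | COCC1=C(CO)[C@@H](c2ccc(OC)c(OC)c2)c2cc(OC)c(OC)cc2C1
F2 | step 11 | ethyl (1S)-1-(3,4-dimethoxyphenyl)-6,7-dimethoxy-3-(methoxymethyl)-1,4-dihydronaphthalene-2-carboxylate | COCC1=C(C(=O)OCC)[C@@H](c2ccc(OC)c(OC)c2)c2cc(OC)c(OC)cc2C1
F3 | step 11 | ethyl (1S,2S,3R)-1-(3,4-dimethoxyphenyl)-6,7-dimethoxy-3-(methoxymethyl)-1,2,3,4-tetrahydronaphthalene-2-carboxylate | COC[C@@H]1Cc2cc(OC)c(OC)cc2[C@H](c2ccc(OC)c(OC)c2)[C@@H]1C(=O)OCC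
F4 | step 11 | [(1S,2S,3R)-1-(3,4-dimethoxyphenyl)-6,7-dimethoxy-3-(methoxymethyl)-1,2,3,4-tetrahydronaphthalen-2-yl]methanol | COC[C@@H]1Cc2cc(OC)c(OC)cc2[C@H](c2ccc(OC)c(OC)c2)[C@@H]1CO
F5 | step 2 | (2E)-3-(2-bromo-4,5-dimethoxyphenyl)prop-2-enoic acid | OC(=O)/C=C/c1cc(OC)c(OC)cc1Br
F6 | step 2 | (2E)-3-(2-bromo-4,5-dimethoxyphenyl)prop-2-enoic 2,2-dimethylpropanoic anhydride | CC(C)(C)C(=O)OC(=O)/C=C/c1cc(OC)c(OC)cc1Br
F7 | step 2 | (4R)-3-[(2E)-3-(2-bromo-4,5-dimethoxyphenyl)prop-2-enoyl]-4-phenyl-1,3-oxazolidin-2-one | O=C1OC[C@@H](c2ccccc2)N1C(=O)/C=C/c1cc(OC)c(OC)cc1Br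
F8 | step 2 | (4R)-3-[(3S)-3-(2-bromo-4,5-dimethoxyphenyl)-3-(3,4-dimethoxyphenyl)propanoyl]-4-phenyl-1,3-oxazolidin-2-one | O=C1OC[C@@H](c2ccccc2)N1C(=O)C[C@@H](c1ccc(OC)c(OC)c1)c1cc(OC)c(OC)cc1Br
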